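**Plan**

1. Cuts: the O–Si bonds and C5–Cl go first. C4a=C5 (aldol condensation) and C8a–C8 (aldol) then open the carbocycle to a 6-alkenyl-2,3-dihydro-4H-pyran-4-one and a C5–C8 keto aldehyde. The pyranone is cut at C4a–C4 and O2–C3 into β-propiolactone and a terminal enyne. The enyne is cut at the carbinol–alkyne bond, the oxolane O–CH2 bond and the crotyl C–C bond.
2. Enabling feature: in the pyran ring (O2, C1, C8a, C4a, C4, C3) the unit O2–C3=C4–C4a is a β-alkoxy enone once C4a is a carbonyl, i.e. the adduct of an alkoxide to an ynone. The rest, O2–C1–C8a–C4a(=O), is the four-membered ring of oxetan-2-one, so inserting the alkyne carbons C4 and C3 between the acyl carbon and the ring oxygen turns the four-membered lactone into the six-membered ring.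
3. Forward: oxolane ring (crotylboration, hydroboration, etherification) → side-chain enynol → pyran ring by two-atom ring expansion of β-propiolactone → C8a–C8 aldol → carbocycle by aldol condensation at C4a → C5 chlorination → desilylation.
4. Stereochemistry: oxolane C2/C3 from reagent-controlled (E)-crotylboration; side-chain carbinol from magnesium chelation by the oxolane oxygen; C7 from (S)-lactic acid (alkylation with self-regeneration of the stereocentre); C8 and C8a from the substrate-controlled anti aldol (Felkin–Anh face, chair transition state).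

Key step: step 13

Remark: core atoms carry isochromene numbers (C1, O2, C3, C4, C4a, C5–C8, C8a) and side-chain atoms C1'–C3'; the target is (7R,8R,8aS) with a (3'S) carbinol and a (2S,3S)-oxolane; metal salts formed by plain deprotonation of a numbered compound and work-up precursors (borinates, ozonides, metal alkoxides) are taken as transient forms of the compounds named.

**Route**

Step 1
Reactants: 1 methacrolein
Product: 2 (3S,4S)-2,4-dimethylhexa-1,5-dien-3-ol
Conditions: trans-2-butene, KOtBu, n-BuLi, THF, −78 → −45 °C; (−)-Ipc2BOMe, −78 °C; BF3·OEt2; 1, −78 °C; then NaOH, H2O2, 0 °C → rt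
Reagents that add atoms: trans-2-butene (C/C=C/C)
Why: Brown asymmetric crotylboration through a closed chair transition state, in which the E-crotyl geometry gives the anti relation and the isopinocampheyl groups derived from (+)-α-pinene direct the crotyl group to the Si face of the aldehyde, so both new stereocentres should be set as (3S,4S).

Step 2
Reactants: 2 (3S,4S)-2,4-dimethylhexa-1,5-dien-3-ol
Product: 3 (3S,4S)-3,5-dimethylhex-5-ene-1,4-diol
Conditions: disiamylborane (from BH3·THF and 2-methyl-2-butene), THF, 0 °C; then NaOH, H2O2, 0 °C → rt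
Reagents that add atoms: hydrogen peroxide (OO)
Why: Hydroboration–oxidation, in which the bulky dialkylborane should add anti-Markovnikov to the monosubstituted vinyl group much faster than to the 1,1-disubstituted isopropenyl group next to the borinate oxygen; no stereocentre is formed or touched.

Step 3
Reactants: 3 (3S,4S)-3,5-dimethylhex-5-ene-1,4-diol
Product: 5 (2S,3S)-3-methyl-2-(prop-1-en-2-yl)oxolane, via primary tosylate 4 (not isolated)
Conditions: TsCl, pyridine, CH2Cl2, 0 °C; then NaH, THF, 0 °C → rt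
Reagents that add atoms: none
Why: Selective sulfonylation of the primary alcohol followed by intramolecular Williamson etherification (5-exo-tet) by the secondary alkoxide; the C–O bond forms at the CH2 carbon, so both stereocentres are retained and the ring is 2,3-trans.

Step 4
Reactants: 5 (2S,3S)-3-methyl-2-(prop-1-en-2-yl)oxolane
Product: 6 1-[(2S,3S)-3-methyloxolan-2-yl]ethan-1-one
Conditions: O3, CH2Cl2, −78 °C; then Me2S, −78 °C → rt
Reagents that add atoms: ozone ([O-][O+]=O)
Why: Ozonolysis with reductive work-up converts the isopropenyl group into the acetyl group; oxolane C2 becomes α to a ketone but already has the more stable trans arrangement, so epimerisation should not erode it.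

Step 5
Reactants: 6 1-[(2S,3S)-3-methyloxolan-2-yl]ethan-1-one
Product: 7 (2S)-2-[(2S,3S)-3-methyloxolan-2-yl]-6-(trimethylsilyl)hexa-3,5-diyn-2-ol
Conditions: 1,4-bis(trimethylsilyl)buta-1,3-diyne, MeLi·LiBr, THF, −78 °C → rt; MgBr2·OEt2, −78 °C; then 6, Et2O/CH2Cl2, −78 °C
Reagents that add atoms: 1,4-bis(trimethylsilyl)buta-1,3-diyne (C[Si](C)(C)C#CC#C[Si](C)(C)C)
Why: Chelation-controlled (Cram chelate) addition of an alkynylmagnesium halide to an α-alkoxy ketone, in which magnesium bridges the carbonyl and ring oxygens and the nucleophile enters from the face of the C2–H bond, anti to ring carbon C3, which should give the (S)-carbinol.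

Step 6
Reactants: 7 (2S)-2-[(2S,3S)-3-methyloxolan-2-yl]-6-(trimethylsilyl)hexa-3,5-diyn-2-ol
Product: 9 (2S,3E)-2-[(2S,3S)-3-methyloxolan-2-yl]hex-3-en-5-yn-2-ol, via silyl enynol 8 (not isolated)
Conditions: LiAlH4, THF, 0 °C → rt; then MeOH, K2CO3, rt
Reagents that add atoms: none
Why: Hydroxyl-directed trans-hydroalumination should reduce only the alkyne next to the carbinol to the (E)-alkene, and methanolysis then cleaves the C(sp)–Si bond; no stereocentre is affected.

Step 7
Reactants: 10 (S)-lactic acid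
Product: 11 (2S,5S)-2-tert-butyl-5-methyl-1,3-dioxolan-4-one
Conditions: pivalaldehyde, TsOH (cat.), H2SO4 (cat.), pentane, reflux, Dean–Stark; recrystallisation
Reagents that add atoms: pivalaldehyde (CC(C)(C)C=O)
Why: Acid-catalysed acetalisation under water removal should give the thermodynamically preferred cis-dioxolanone, in which the acetal carbon is set by the lactic acid stereocentre.

Step 8
Reactants: 11 (2S,5S)-2-tert-butyl-5-methyl-1,3-dioxolan-4-one
Product: 12 (2S,5R)-5-[(benzyloxy)methyl]-2-tert-butyl-5-methyl-1,3-dioxolan-4-one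
Conditions: LiN(iPr)2, THF, −78 °C; BnOCH2Cl, −78 → −30 °C
Reagents that add atoms: benzyl chloromethyl ether (ClCOCc1ccccc1)
Why: Alkylation of the dioxolanone lithium enolate (self-regeneration of the stereocentre), in which the electrophile enters anti to the tert-butyl group, so the benzyloxymethyl group takes the place of the former hydrogen and the quaternary centre (future C7) forms with retention.

Step 9
Reactants: 12 (2S,5R)-5-[(benzyloxy)methyl]-2-tert-butyl-5-methyl-1,3-dioxolan-4-one
Product: 13 (3R)-4-(benzyloxy)-3-hydroxy-3-methylbutan-2-one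
Conditions: MeLi, THF, −78 °C; aqueous work-up
Reagents that add atoms: methyllithium ([Li]C)
Why: Organolithium addition to the dioxolanone carbonyl gives a tetrahedral alkoxide that should survive at low temperature and collapse on work-up to the methyl ketone with loss of pivalaldehyde, leaving the quaternary stereocentre untouched.

Step 10
Reactants: 13 (3R)-4-(benzyloxy)-3-hydroxy-3-methylbutan-2-one
Product: 14 (3R)-4-(benzyloxy)-3-methyl-3-[(triethylsilyl)oxy]butan-2-one
Conditions: Et3SiOTf, 2,6-lutidine, CH2Cl2, −78 → 0 °C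
Reagents that add atoms: triethylsilyl trifluoromethanesulfonate (CC[Si](CC)(CC)OS(=O)(=O)C(F)(F)F)
Why: Silylation of the hindered tertiary alcohol with a silyl triflate and a hindered pyridine base; no stereochemical change.

Step 11
Reactants: 14 (3R)-4-(benzyloxy)-3-methyl-3-[(triethylsilyl)oxy]butan-2-one
Product: 15 (3R)-4-hydroxy-3-methyl-3-[(triethylsilyl)oxy]butan-2-one
Conditions: H2 (1 atm), Pd/C (cat.), EtOAc, rt
Reagents that add atoms: none
Why: Hydrogenolysis of the benzyl ether on Pd/C in a non-protic solvent should leave the ketone and the silyl ether intact.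

Step 12
Reactants: 15 (3R)-4-hydroxy-3-methyl-3-[(triethylsilyl)oxy]butan-2-one
Product: 16 (2R)-2-methyl-3-oxo-2-[(triethylsilyl)oxy]butanal
Conditions: Dess–Martin periodinane, CH2Cl2, 0 °C → rt; used at once
Reagents that add atoms: none
Why: Dess–Martin oxidation of the primary alcohol to the aldehyde, whose α-carbon is quaternary and therefore cannot epimerise.

Step 13
Reactants: 9 (2S,3E)-2-[(2S,3S)-3-methyloxolan-2-yl]hex-3-en-5-yn-2-ol; 17 β-propiolactone
Product: 19 6-[(1E,3S)-3-hydroxy-3-[(2S,3S)-3-methyloxolan-2-yl]but-1-en-1-yl]-2,3-dihydro-4H-pyran-4-one, via lithium alkoxide ynone 18 (not isolated)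
Conditions: n-BuLi (2 equiv), THF, −78 °C; then add to 17 (1.5 equiv), THF, −78 → 0 °C; MeOH, rt
Reagents that add atoms: none
Why: Proposed new method: the dilithio derivative of 9 (alkoxide and acetylide) attacks the lactone carbonyl of 17 as a hard nucleophile, the strained tetrahedral adduct collapses with acyl–oxygen cleavage to the ynone alkoxide 18, and this alkoxide adds to the ynone β-carbon C3, so that the two alkyne carbons end up between the acyl carbon C4a and the ring oxygen O2 and the four-membered ring becomes the six-membered 2,3-dihydro-4H-pyran-4-one after protonation at C4 by methanol. The closest known reaction types are the conversion of lactones and N-methoxy-N-methylamides into ynones by lithium acetylides, acyl–oxygen opening of β-lactones by hard nucleophiles, and the base-mediated cyclisation of β-hydroxy ynones to dihydropyranones; their union in one flask on a β-lactone is the untested element. The only ring closed is the pyranone, by 6-endo-dig attack of oxygen, which is favoured for an ynone because the polarised β-carbon is the endo position, whereas 5-exo-dig closure would need attack at the α-carbon. No stereocentre is created (C1 and C8a are CH2 at this stage and the enol ether geometry is fixed by the ring), and the three stereocentres of 9 are remote, with the tertiary allylic alcohol masked as its lithium alkoxide. The step needs carbonyl attack instead of SN2 opening at the CH2–O carbon or α-deprotonation of 17 (a lithium acetylide without Lewis acid at −78 °C is hard and only moderately basic), mono-addition (inverse addition to excess 17, and ring closure turns the ynone into a far less electrophilic vinylogous ester), and 1,4- instead of 1,6-addition of the alkoxide to the enynone (six- versus eight-membered ring).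

Step 14
Reactants: 19 6-[(1E,3S)-3-hydroxy-3-[(2S,3S)-3-methyloxolan-2-yl]but-1-en-1-yl]-2,3-dihydro-4H-pyran-4-one; 16 (2R)-2-methyl-3-oxo-2-[(triethylsilyl)oxy]butanal
Product: 20 (3S)-3-[(1R,2R)-1-hydroxy-2-methyl-3-oxo-2-[(triethylsilyl)oxy]butyl]-6-[(1E,3S)-3-hydroxy-3-[(2S,3S)-3-methyloxolan-2-yl]but-1-en-1-yl]-2,3-dihydro-4H-pyran-4-one
Conditions: LiN(iPr)2 (2.1 equiv), THF, −78 °C; 16, −78 °C; cold quench
Reagents that add atoms: none
Why: Lithium enolate aldol addition, in which kinetic deprotonation at C8a gives the ring-fixed E-enolate that adds through a chair Zimmerman–Traxler transition state (anti aldol, C8a relative to C8) to the Felkin–Anh face of the α-silyloxy aldehyde (silyloxy group anti to the nucleophile, which passes the methyl group), so C8 and C8a should follow from C7 with the configuration of the target.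

Step 15
Reactants: 20 (3S)-3-[(1R,2R)-1-hydroxy-2-methyl-3-oxo-2-[(triethylsilyl)oxy]butyl]-6-[(1E,3S)-3-hydroxy-3-[(2S,3S)-3-methyloxolan-2-yl]but-1-en-1-yl]-2,3-dihydro-4H-pyran-4-one
Product: 21 (3S)-3-[(1R,2R)-2-methyl-3-oxo-1,2-bis[(triethylsilyl)oxy]butyl]-6-[(1E,3S)-3-[(2S,3S)-3-methyloxolan-2-yl]-3-[(triethylsilyl)oxy]but-1-en-1-yl]-2,3-dihydro-4H-pyran-4-one
Conditions: Et3SiOTf (2.5 equiv), 2,6-lutidine, CH2Cl2, −78 → 0 °C
Reagents that add atoms: triethylsilyl trifluoromethanesulfonate (CC[Si](CC)(CC)OS(=O)(=O)C(F)(F)F)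
Why: Silyl triflate silylation protects the secondary C8 alcohol against retro-aldol cleavage and the tertiary allylic alcohol against ionisation; no stereocentre is touched.

Step 16
Reactants: 21 (3S)-3-[(1R,2R)-2-methyl-3-oxo-1,2-bis[(triethylsilyl)oxy]butyl]-6-[(1E,3S)-3-[(2S,3S)-3-methyloxolan-2-yl]-3-[(triethylsilyl)oxy]but-1-en-1-yl]-2,3-dihydro-4H-pyran-4-one
Product: 23 (7R,8R,8aS)-7-methyl-3-[(1E,3S)-3-[(2S,3S)-3-methyloxolan-2-yl]-3-[(triethylsilyl)oxy]but-1-en-1-yl]-7,8-bis[(triethylsilyl)oxy]-1,7,8,8a-tetrahydro-6H-isochromen-6-one, via tertiary aldol 22 (not isolated)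
Conditions: LiN(SiMe3)2 (1.1 equiv), THF, −78 → −20 °C; aqueous work-up; then PPTS (cat.), CH2Cl2, rt
Reagents that add atoms: none
Why: Intramolecular aldol condensation, in which the methyl ketone (its other α-carbon, C7, is quaternary) is deprotonated kinetically at CH3, the enolate adds 1,2 to the vinylogous ester carbonyl C4a in a six-membered ring closure (Stork–Danheiser-type addition), and the resulting 4-hydroxy-4H-pyran ionises under mild acid to a pyrylium-type cation that loses the α-keto proton at C5, giving the push–pull dienone with C8a unchanged.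

Step 17
Reactants: 23 (7R,8R,8aS)-7-methyl-3-[(1E,3S)-3-[(2S,3S)-3-methyloxolan-2-yl]-3-[(triethylsilyl)oxy]but-1-en-1-yl]-7,8-bis[(triethylsilyl)oxy]-1,7,8,8a-tetrahydro-6H-isochromen-6-one
Product: 24 (7R,8R,8aS)-5-chloro-7-methyl-3-[(1E,3S)-3-[(2S,3S)-3-methyloxolan-2-yl]-3-[(triethylsilyl)oxy]but-1-en-1-yl]-7,8-bis[(triethylsilyl)oxy]-1,7,8,8a-tetrahydro-6H-isochromen-6-one
Conditions: N-chlorosuccinimide (1.05 equiv), MeCN, 0 °C → rt
Reagents that add atoms: N-chlorosuccinimide (O=C1CCC(=O)N1Cl)
Why: Electrophilic chlorination of the doubly vinylogous ester at C5, the carbon α to the ketone and the terminus of the O2–C3=C4–C4a=C5 donor system, as is usual for this position of isochromenone (azaphilone-type) chromophores.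

Step 18
Reactants: 24 (7R,8R,8aS)-5-chloro-7-methyl-3-[(1E,3S)-3-[(2S,3S)-3-methyloxolan-2-yl]-3-[(triethylsilyl)oxy]but-1-en-1-yl]-7,8-bis[(triethylsilyl)oxy]-1,7,8,8a-tetrahydro-6H-isochromen-6-one
Product: 25 (7R,8R,8aS)-5-chloro-7,8-dihydroxy-3-[(1E,3S)-3-hydroxy-3-[(2S,3S)-3-methyloxolan-2-yl]but-1-en-1-yl]-7-methyl-1,7,8,8a-tetrahydro-6H-isochromen-6-one
Conditions: HF·pyridine, pyridine, THF, 0 °C → rt
Reagents that add atoms: none
Why: Fluoride-mediated cleavage of the three triethylsilyl ethers under buffered, non-basic conditions that should avoid both acid ionisation of the tertiary allylic alcohol and base-induced elimination of the C8 hydroxyl.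

**Compound list**

1 | methacrolein (2-methylprop-2-enal) | CC(=C)C=O | starting material
2 | (3S,4S)-2,4-dimethylhexa-1,5-dien-3-ol | C=C[C@H](C)[C@H](O)C(C)=C | intermediate
3 | (3S,4S)-3,5-dimethylhex-5-ene-1,4-diol | OCC[C@H](C)[C@H](O)C(C)=C | intermediate
4 | (3S,4S)-4-hydroxy-3,5-dimethylhex-5-en-1-yl 4-methylbenzenesulfonate | Cc1ccc(cc1)S(=O)(=O)OCC[C@H](C)[C@H](O)C(C)=C | intermediate
5 | (2S,3S)-3-methyl-2-(prop-1-en-2-yl)oxolane | C[C@H]1CCO[C@@H]1C(C)=C | intermediate
6 | 1-[(2S,3S)-3-methyloxolan-2-yl]ethan-1-one | C[C@H]1CCO[C@@H]1C(C)=O | intermediate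
7 | (2S)-2-[(2S,3S)-3-methyloxolan-2-yl]-6-(trimethylsilyl)hexa-3,5-diyn-2-ol | C[C@H]1CCO[C@@H]1[C@@](C)(O)C#CC#C[Si](C)(C)C | intermediate
8 | (2S,3E)-2-[(2S,3S)-3-methyloxolan-2-yl]-6-(trimethylsilyl)hex-3-en-5-yn-2-ol | C[C@H]1CCO[C@@H]1[C@@](C)(O)/C=C/C#C[Si](C)(C)C | intermediate
9 | (2S,3E)-2-[(2S,3S)-3-methyloxolan-2-yl]hex-3-en-5-yn-2-ol | C[C@H]1CCO[C@@H]1[C@@](C)(O)/C=C/C#C | intermediate
10 | (S)-lactic acid | C[C@H](O)C(=O)O | starting material
11 | (2S,5S)-2-tert-butyl-5-methyl-1,3-dioxolan-4-one | C[C@@H]1O[C@H](C(C)(C)C)OC1=O | intermediate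
12 | (2S,5R)-5-[(benzyloxy)methyl]-2-tert-butyl-5-methyl-1,3-dioxolan-4-one | C[C@]1(COCc2ccccc2)O[C@H](C(C)(C)C)OC1=O | intermediate
13 | (3R)-4-(benzyloxy)-3-hydroxy-3-methylbutan-2-one | CC(=O)[C@](C)(O)COCc1ccccc1 | intermediate
14 | (3R)-4-(benzyloxy)-3-methyl-3-[(triethylsilyl)oxy]butan-2-one | CC(=O)[C@](C)(O[Si](CC)(CC)CC)COCc1ccccc1 | intermediate
15 | (3R)-4-hydroxy-3-methyl-3-[(triethylsilyl)oxy]butan-2-one | CC(=O)[C@](C)(O[Si](CC)(CC)CC)CO | intermediate
16 | (2R)-2-methyl-3-oxo-2-[(triethylsilyl)oxy]butanal | CC(=O)[C@](C)(O[Si](CC)(CC)CC)C=O | intermediate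
17 | β-propiolactone (oxetan-2-one) | O=C1CCO1 | starting material
18 | dilithium (6E,8S)-8-[(2S,3S)-3-methyloxolan-2-yl]-3-oxonon-6-en-4-yne-1,8-bis(olate) | C[C@H]1CCO[C@@H]1[C@@](C)([O-])/C=C/C#CC(=O)CC[O-].[Li+].[Li+] | intermediate
19 | 6-[(1E,3S)-3-hydroxy-3-[(2S,3S)-3-methyloxolan-2-yl]but-1-en-1-yl]-2,3-dihydro-4H-pyran-4-one | C[C@H]1CCO[C@@H]1[C@@](C)(O)/C=C/C1=CC(=O)CCO1 | intermediate
20 | (3S)-3-[(1R,2R)-1-hydroxy-2-methyl-3-oxo-2-[(triethylsilyl)oxy]butyl]-6-[(1E,3S)-3-hydroxy-3-[(2S,3S)-3-methyloxolan-2-yl]but-1-en-1-yl]-2,3-dihydro-4H-pyran-4-one | C[C@H]1CCO[C@@H]1[C@@](C)(O)/C=C/C1=CC(=O)[C@@H](CO1)[C@@H](O)[C@@](C)(O[Si](CC)(CC)CC)C(C)=O | intermediate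
21 | (3S)-3-[(1R,2R)-2-methyl-3-oxo-1,2-bis[(triethylsilyl)oxy]butyl]-6-[(1E,3S)-3-[(2S,3S)-3-methyloxolan-2-yl]-3-[(triethylsilyl)oxy]but-1-en-1-yl]-2,3-dihydro-4H-pyran-4-one | C[C@H]1CCO[C@@H]1[C@@](C)(O[Si](CC)(CC)CC)/C=C/C1=CC(=O)[C@@H](CO1)[C@@H](O[Si](CC)(CC)CC)[C@@](C)(O[Si](CC)(CC)CC)C(C)=O | intermediate
22 | (7R,8R,8aS)-4a-hydroxy-7-methyl-3-[(1E,3S)-3-[(2S,3S)-3-methyloxolan-2-yl]-3-[(triethylsilyl)oxy]but-1-en-1-yl]-7,8-bis[(triethylsilyl)oxy]-4a,5,8,8a-tetrahydro-1H-isochromen-6(7H)-one (C4a epimers, centre removed in the same step) | C[C@H]1CCO[C@@H]1[C@@](C)(O[Si](CC)(CC)CC)/C=C/C1=CC2(O)CC(=O)[C@](C)(O[Si](CC)(CC)CC)[C@H](O[Si](CC)(CC)CC)[C@@H]2CO1 | intermediate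
23 | (7R,8R,8aS)-7-methyl-3-[(1E,3S)-3-[(2S,3S)-3-methyloxolan-2-yl]-3-[(triethylsilyl)oxy]but-1-en-1-yl]-7,8-bis[(triethylsilyl)oxy]-1,7,8,8a-tetrahydro-6H-isochromen-6-one | C[C@H]1CCO[C@@H]1[C@@](C)(O[Si](CC)(CC)CC)/C=C/C1=CC2=CC(=O)[C@](C)(O[Si](CC)(CC)CC)[C@H](O[Si](CC)(CC)CC)[C@@H]2CO1 | intermediate
24 | (7R,8R,8aS)-5-chloro-7-methyl-3-[(1E,3S)-3-[(2S,3S)-3-methyloxolan-2-yl]-3-[(triethylsilyl)oxy]but-1-en-1-yl]-7,8-bis[(triethylsilyl)oxy]-1,7,8,8a-tetrahydro-6H-isochromen-6-one | C[C@H]1CCO[C@@H]1[C@@](C)(O[Si](CC)(CC)CC)/C=C/C1=CC2=C(Cl)C(=O)[C@](C)(O[Si](CC)(CC)CC)[C@H](O[Si](CC)(CC)CC)[C@@H]2CO1 | intermediate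
25 | (7R,8R,8aS)-5-chloro-7,8-dihydroxy-3-[(1E,3S)-3-hydroxy-3-[(2S,3S)-3-methyloxolan-2-yl]but-1-en-1-yl]-7-methyl-1,7,8,8a-tetrahydro-6H-isochromen-6-one | C[C@H]1CCO[C@@H]1[C@@](C)(O)/C=C/C1=CC2=C(Cl)C(=O)[C@](C)(O)[C@H](O)[C@@H]2CO1 | target

**Count and risks**

Total steps: 18. Longest linear sequence: 12 (steps 1–6 and 13–18).

Step 13 (ring expansion of the four-membered lactone). What may go wrong: proton abstraction from the lactone with β-elimination to acrylate, attack at the CH2–O carbon instead of the carbonyl, or a second acetylide addition to the transient ynone before the alkoxide closes the ring. Fallback, setting out from 9: the dilithio derivative of 9 is acylated with N-methoxy-N-methyl-3-[(tert-butyldimethylsilyl)oxy]propanamide, whose chelated tetrahedral adduct should secure mono-addition, to give the silyl-protected ynone (6E,8S)-1-[(tert-butyldimethylsilyl)oxy]-8-hydroxy-8-[(2S,3S)-3-methyloxolan-2-yl]non-6-en-4-yn-3-one F1. Removal of the silyl group with HF·pyridine and treatment with K2CO3 in MeOH should close the free β-hydroxy ynone 6-endo-dig, and the route is rejoined at 19; the pyran ring is then built directly in its final size.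

Step 16 (carbocycle by aldol condensation at the vinylogous ester carbonyl). What may go wrong: an unfavourable equilibrium for 1,2-addition of the ketone enolate to the poorly electrophilic C4a carbonyl, or competing deprotonation at C8a with loss of the C8 silyloxy group. Fallback, setting out from 21: the methyl ketone is converted with LiN(SiMe3)2 and Me3SiCl at −78 °C into the trimethylsilyl enol ether (3S)-3-[(1R,2R)-2-methyl-1,2-bis[(triethylsilyl)oxy]-3-[(trimethylsilyl)oxy]but-3-en-1-yl]-6-[(1E,3S)-3-[(2S,3S)-3-methyloxolan-2-yl]-3-[(triethylsilyl)oxy]but-1-en-1-yl]-2,3-dihydro-4H-pyran-4-one F2. The pyranone is then activated as a 4-silyloxypyrylium-type cation with catalytic Me3SiOTf (2,6-di-tert-butylpyridine, CH2Cl2, −78 → 0 °C); intramolecular Mukaiyama addition at C4a and loss of silanol should give 23, where the route is rejoined. The acceptor is thus made electrophilic instead of the donor being made basic.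

Step 14 (aldol union at C8a–C8). What may go wrong: proton transfer from the methyl ketone of 16 to the basic enolate, retro-aldol cleavage on warming, and incomplete facial control at the α-quaternary aldehyde. Fallback, setting out from 19: treatment with LiN(iPr)2 (2 equiv) and Et3SiCl gives the bis-silylated 2-silyloxy diene triethyl({6-[(1E,3S)-3-[(2S,3S)-3-methyloxolan-2-yl]-3-[(triethylsilyl)oxy]but-1-en-1-yl]-2H-pyran-4-yl}oxy)silane F3. A BF3·OEt2-mediated Mukaiyama aldol addition of F3 to 16 (CH2Cl2, −78 °C; open transition state, no basic enolate, Felkin–Anh face) should give (3S)-3-[(1R,2R)-1-hydroxy-2-methyl-3-oxo-2-[(triethylsilyl)oxy]butyl]-6-[(1E,3S)-3-[(2S,3S)-3-methyloxolan-2-yl]-3-[(triethylsilyl)oxy]but-1-en-1-yl]-2,3-dihydro-4H-pyran-4-one F4. Silylation of the C8 hydroxyl under the conditions of step 15 rejoins the route at 21.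

**Further compounds**

F1 | step 13 | (6E,8S)-1-[(tert-butyldimethylsilyl)oxy]-8-hydroxy-8-[(2S,3S)-3-methyloxolan-2-yl]non-6-en-4-yn-3-one | C[C@H]1CCO[C@@H]1[C@@](C)(O)/C=C/C#CC(=O)CCO[Si](C)(C)C(C)(C)C
F2 | step 16 | (3S)-3-[(1R,2R)-2-methyl-1,2-bis[(triethylsilyl)oxy]-3-[(trimethylsilyl)oxy]but-3-en-1-yl]-6-[(1E,3S)-3-[(2S,3S)-3-methyloxolan-2-yl]-3-[(triethylsilyl)oxy]but-1-en-1-yl]-2,3-dihydro-4H-pyran-4-one | C[C@H]1CCO[C@@H]1[C@@](C)(O[Si](CC)(CC)CC)/C=C/C1=CC(=O)[C@@H](CO1)[C@@H](O[Si](CC)(CC)CC)[C@@](C)(O[Si](CC)(CC)CC)C(=C)O[Si](C)(C)C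
F3 | step 14 | triethyl({6-[(1E,3S)-3-[(2S,3S)-3-methyloxolan-2-yl]-3-[(triethylsilyl)oxy]but-1-en-1-yl]-2H-pyran-4-yl}oxy)silane | C[C@H]1CCO[C@@H]1[C@@](C)(O[Si](CC)(CC)CC)/C=C/C1=CC(O[Si](CC)(CC)CC)=CCO1
F4 | step 14 | (3S)-3-[(1R,2R)-1-hydroxy-2-methyl-3-oxo-2-[(triethylsilyl)oxy]butyl]-6-[(1E,3S)-3-[(2S,3S)-3-methyloxolan-2-yl]-3-[(triethylsilyl)oxy]but-1-en-1-yl]-2,3-dihydro-4H-pyran-4-one | C[C@H]1CCO[C@@H]1[C@@](C)(O[Si](CC)(CC)CC)/C=C/C1=CC(=O)[C@@H](CO1)[C@@H](O)[C@@](C)(O[Si](CC)(CC)CC)C(C)=O
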